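In this flask reagent clears catalyst intermediate B far faster than catalyst intermediate A, at 28 /s against 0.46 /s per intermediate with reagent as charged, so I leave catalyst intermediate B aside and look for the catalyst in catalyst intermediate A.

starting material 20 mM; second substrate 20.0 mM; reagent 21.0 mM; free catalyst 2.0 mM; impurity 0.56 mM

    free catalyst + impurity → spent catalyst (k1 = 26600 /M/s)
    second substrate + free catalyst ⇌ catalyst intermediate B (K2 = 71 /M, k2 = 68.7 /M/s)
    reagent + catalyst intermediate A → free catalyst + target (k3 = 22.0 /M/s)
    reagent + catalyst intermediate B → free catalyst + second product (k4 = 1340 /M/s)
    starting material + free catalyst ⇌ catalyst intermediate A (K5 = 153 /M, k5 = 60.5 /M/s)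

- what is bound to the catalyst counts as converted
- charge of starting material (flask): 20 mM

- the form that holds most of the catalyst when 30% of the starting material are converted (catalyst intermediate A / free catalyst / spent catalyst / catalyst intermediate B)
- its share of the catalyst then

In this flask the impurity meets free catalyst at 14.9 /s, faster than starting material binds it at 1.2 /s, so I book 28.0% of the catalyst as spent and 1.44 mM as working.

The bench rule for the rest treats binding as an equilibrium. With K its equilibrium constant and [S] the free starting material, it gives a/f = K[S], where a is catalyst intermediate A and f free catalyst. That is 3.1 at the charge. But the rule asks that catalyst intermediate A falls back to free catalyst and starting material ahead of its removal by reagent, and with reagent as charged the falling back is slower, at 0.395 /s against 0.46 /s. So I balance making against both losses, with k the binding rate constant, c the rate constant of reagent with catalyst intermediate A, and [R] the reagent: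

a/f = K[S] / (1 + [R]/R*)

R* = k/(K·c) = 18.0 mM

R*, the border reagent, is the reagent concentration at which removal equals falling back. The charge 21.0 mM stands above it, so the balance taken at the charges gives 1.41, not 3.1.

At 30% conversion, [S] is 14.0 mM. I cannot reckon the reagent by hand, but the target made caps it at 16.4 mM. So:

a/f lies between 1.12 and 2.14

share of catalyst intermediate A, with catalyst intermediate B left aside, about 38.0% to 49.1%

Even the low end exceeds the spent share, and its a/f stands above 1, so I name catalyst intermediate A the resting state.

The forecast says catalyst intermediate A at 45%: “A turns over slowly, so it is the resting state.”

The flask gives catalyst intermediate A at 44.8%, with free catalyst at 24.9%. Later, at 60.0 s, reagent is down to 0.0411 mM, far below R* of 18.0 mM. The balance then gives 2.05, and the flask holds 44.0% as catalyst intermediate A against 21.4% as free catalyst, a ratio of 2.06.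

Its constants were set for the occasion; the flask was simulated.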